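**Retrosynthetic overview**
The two benzyl ethers on the catechol are removed last, and before that the ester C–O bond is cut to give (S)-14-methylhexadecan-1-ol and 2,3-bis(benzyloxy)benzoic acid.
The strategy rests on the unbranched methylene run C1–C13 between the ester oxygen and the methyl-bearing stereocentre C14: its C11–C12 bond is made by anodic decarboxylative coupling of (S)-4-methylhexanoic acid with the monomethyl ester of dodecanedioic acid.
C14 is bought as (S)-2-methylbutan-1-ol and is carried through a malonate two-carbon homologation that makes or breaks no bond at that carbon.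
No ring is formed: the benzene ring comes intact from 2,3-dihydroxybenzoic acid, the C11–C12 bond is made first and the ester C–O bond afterwards.

Key step: step 5

Remark: commercial (S)-(−)-2-methylbutan-1-ol of high enantiomeric purity is assumed; C1–C16 number the hexadecyl chain from the OCH2 carbon.

**Route**

Step 1
Reactants: 1 (S)-2-methylbutan-1-ol
Product: 2 (S)-2-methylbutyl 4-methylbenzenesulfonate
Conditions: TsCl, Et3N, DMAP (cat.), CH2Cl2, 0 °C → rt
Reagents that add atoms: p-toluenesulfonyl chloride, Cc1ccc(cc1)S(Cl)(=O)=O
Why: O-sulfonylation of a primary alcohol turns the hydroxyl into a leaving group without touching the neighbouring stereocentre.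

Step 2
Reactants: 2 (S)-2-methylbutyl 4-methylbenzenesulfonate; 3 diethyl malonate
Product: 5 diethyl 2-[(2S)-2-methylbutyl]malonate, via sodium enolate of diethyl malonate 4 (not isolated)
Conditions: 3 (excess), NaH, THF/DMF, 0 °C; then 2, 80 °C
Reagents that add atoms: none
Why: malonic ester alkylation, an SN2 displacement of tosylate at the primary CH2 by the soft malonate carbanion in a dipolar aprotic medium, with excess malonate to hold back dialkylation and the stereocentre one carbon away from the reacting centre.

Step 3
Reactants: 5 diethyl 2-[(2S)-2-methylbutyl]malonate
Product: 6 2-[(2S)-2-methylbutyl]malonic acid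
Conditions: KOH, EtOH/H2O, reflux; then HCl (aq.), 0 °C
Reagents that add atoms: potassium hydroxide, [K+].[OH-]
Why: saponification of both ethyl esters by acyl substitution, followed by cold acidification so that the diacid is obtained before it decarboxylates.

Step 4
Reactants: 6 2-[(2S)-2-methylbutyl]malonic acid
Product: 7 (S)-4-methylhexanoic acid
Conditions: neat, 170–180 °C until gas evolution stops; then distillation under reduced pressure
Reagents that add atoms: none
Why: thermal decarboxylation of a malonic acid through a six-membered cyclic transition state; the stereocentre is gamma to the remaining carboxyl group and cannot enolise.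

Step 5
Reactants: 7 (S)-4-methylhexanoic acid; 8 dodecanedioic acid monomethyl ester (12-methoxy-12-oxododecanoic acid)
Product: 9 methyl (S)-14-methylhexadecanoate
Conditions: smooth Pt foil anode, Pt cathode, undivided cell, 8 (3 equiv), NaOMe (about 5 mol% of total acid), MeOH, constant current at high anodic current density (about 0.2 A cm−2), 40–50 °C, until the electrolyte turns faintly alkaline
Reagents that add atoms: none
Why: Kolbe electrolysis: at the platinum anode each carboxylate gives up one electron and loses CO2, so that 7 delivers the primary 3-methylpentyl radical and 8 the primary 10-(methoxycarbonyl)decyl radical, which pair in the radical-rich layer at the electrode surface to forge the C11–C12 sp3–sp3 bond. The closest known reaction type is the crossed Kolbe coupling of a methyl-branched fatty acid with a half ester of an α,ω-diacid, the classical anodic chain extension of fatty acids. No ring closes and no stereocentre is created; C14 lies two carbons from the radical carbon C12 and has no easy hydrogen-shift or fragmentation path to it, so its configuration should be retained. The step needs cross- over self-coupling, which is statistical only, and is steered by the threefold excess of cheap 8; the self-coupled products (volatile 3,8-dimethyldecane and the far more polar dimethyl docosanedioate) should be easy to remove by distillation and chromatography. Over-oxidation of the radicals to cations is held back because neither acid is branched at its alpha carbon and the electrolysis runs on smooth platinum at high current density in weakly acidic methanol, where the methyl ester of 8 is inert.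

Step 6
Reactants: 9 methyl (S)-14-methylhexadecanoate
Product: 10 (S)-14-methylhexadecan-1-ol
Conditions: LiAlH4, THF, 0 °C → rt; then H2O
Reagents that add atoms: none
Why: hydride reduction of an unhindered methyl ester to the primary alcohol, with no other reducible group present and no bond at C14 involved.

Step 7
Reactants: 11 2,3-dihydroxybenzoic acid
Product: 12 benzyl 2,3-bis(benzyloxy)benzoate
Conditions: BnBr (3.5 equiv), K2CO3, DMF, 60 °C
Reagents that add atoms: benzyl bromide, BrCc1ccccc1
Why: exhaustive Williamson O-alkylation of both phenoxides and the carboxylate, with excess benzyl bromide and warming in DMF to bring in the hydrogen-bonded 2-hydroxyl as well.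

Step 8
Reactants: 12 benzyl 2,3-bis(benzyloxy)benzoate
Product: 13 2,3-bis(benzyloxy)benzoic acid
Conditions: KOH, dioxane/H2O, reflux; then HCl (aq.)
Reagents that add atoms: potassium hydroxide, [K+].[OH-]
Why: saponification cleaves only the benzyl ester, since aryl benzyl ethers are stable to aqueous base.

Step 9
Reactants: 10 (S)-14-methylhexadecan-1-ol; 13 2,3-bis(benzyloxy)benzoic acid
Product: 14 (S)-14-methylhexadecyl 2,3-bis(benzyloxy)benzoate
Conditions: DCC, DMAP (cat.), CH2Cl2, 0 °C → rt
Reagents that add atoms: none
Why: Steglich esterification, in which the carbodiimide activates the acid and DMAP transfers the acyl group to the unhindered primary alcohol under neutral conditions that leave the benzyl ethers alone.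

Step 10
Reactants: 14 (S)-14-methylhexadecyl 2,3-bis(benzyloxy)benzoate
Product: 15 Gentiside C, (S)-14-methylhexadecyl 2,3-dihydroxybenzoate
Conditions: H2 (1 atm), 10% Pd/C, EtOAc, rt
Reagents that add atoms: none
Why: catalytic hydrogenolysis cleaves both benzylic C–O bonds of the aryl benzyl ethers, while the alkyl ester, which has no benzylic C–O bond, the benzene ring and the remote stereocentre are untouched.

**Compound list**
1 | (S)-2-methylbutan-1-ol | CC[C@H](C)CO | starting material
2 | (S)-2-methylbutyl 4-methylbenzenesulfonate | CC[C@H](C)COS(=O)(=O)c1ccc(C)cc1 | intermediate
3 | diethyl malonate | CCOC(=O)CC(=O)OCC | starting material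
4 | sodium enolate of diethyl malonate | [Na+].CCOC(=O)[CH-]C(=O)OCC | intermediate (not isolated)
5 | diethyl 2-[(2S)-2-methylbutyl]malonate | CC[C@H](C)CC(C(=O)OCC)C(=O)OCC | intermediate
6 | 2-[(2S)-2-methylbutyl]malonic acid | CC[C@H](C)CC(C(=O)O)C(=O)O | intermediate
7 | (S)-4-methylhexanoic acid | CC[C@H](C)CCC(=O)O | intermediate
8 | dodecanedioic acid monomethyl ester | COC(=O)CCCCCCCCCCC(=O)O | starting material
9 | methyl (S)-14-methylhexadecanoate | CC[C@H](C)CCCCCCCCCCCCC(=O)OC | intermediate
10 | (S)-14-methylhexadecan-1-ol | CC[C@H](C)CCCCCCCCCCCCCO | intermediate
11 | 2,3-dihydroxybenzoic acid | O=C(O)c1cccc(O)c1O | starting material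
12 | benzyl 2,3-bis(benzyloxy)benzoate | O=C(OCc1ccccc1)c1cccc(OCc2ccccc2)c1OCc1ccccc1 | intermediate
13 | 2,3-bis(benzyloxy)benzoic acid | O=C(O)c1cccc(OCc2ccccc2)c1OCc1ccccc1 | intermediate
14 | (S)-14-methylhexadecyl 2,3-bis(benzyloxy)benzoate | CC[C@H](C)CCCCCCCCCCCCCOC(=O)c1cccc(OCc2ccccc2)c1OCc1ccccc1 | intermediate
15 | Gentiside C, (S)-14-methylhexadecyl 2,3-dihydroxybenzoate | CC[C@H](C)CCCCCCCCCCCCCOC(=O)c1cccc(O)c1O | target

**Step count**
Total step count: 10.
Longest linear sequence: 8 steps (steps 1, 2, 3, 4, 5, 6, 9 and 10, from 1 to 15); steps 7 and 8 form the short arene branch.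

**Steps most likely to fail**

1. Step 5. The two radicals may pair mainly with their own kind, or be oxidised further at the anode to cations that end as ethers and alkenes, and the electrode may foul, so that too little of the cross-coupled ester forms. The fallback sets out from 7 and makes the neighbouring C10–C11 bond by a polar coupling instead. Reduction of 7 with LiAlH4 in THF should give (S)-4-methylhexan-1-ol F1. Bromination with CBr4 and PPh3 in CH2Cl2 should give (S)-1-bromo-4-methylhexane F2. Magnesium turnings in THF convert this to (S)-(4-methylhexyl)magnesium bromide F3. Copper-catalysed sp3–sp3 coupling of F3 with commercial methyl 10-bromodecanoate (COC(=O)CCCCCCCCCBr; Li2CuCl4 cat., THF/NMP, 0 °C) should give the same ester, and the route is rejoined at 9.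

2. Step 2. Displacement at the beta-branched primary carbon may be sluggish, so that dialkylation of the malonate and elimination or solvolysis of the tosylate take over. The fallback sets out from 1 and brings in the two carbons by olefination. Oxidation of 1 with TEMPO (cat.), NaOCl and KBr in CH2Cl2/H2O at 0 °C should give (S)-2-methylbutanal F4, used at once and kept away from base to protect its alpha stereocentre. Wittig reaction with commercial ethyl (triphenylphosphoranylidene)acetate in CH2Cl2 at rt should give ethyl (S,E)-4-methylhex-2-enoate F5; the alkene geometry does not matter. Hydrogenation over 10% Pd/C in EtOAc should give ethyl (S)-4-methylhexanoate F6. Saponification with LiOH in THF/H2O and acidification with HCl returns the route at 7.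

3. Step 9. The activated acid may rearrange to an unreactive N-acylurea faster than it acylates the waxy, poorly soluble long-chain alcohol, leaving the esterification incomplete. The fallback sets out from 10 and reverses the roles of the partners, forming the ester by O-alkylation. Treatment of 10 with MsCl and Et3N in CH2Cl2 at 0 °C should give (S)-14-methylhexadecyl methanesulfonate F7. This is displaced in DMF at 60 °C by caesium 2,3-bis(benzyloxy)benzoate F8, made in the flask from 13 and Cs2CO3, and the route is rejoined at 14.

**Further compounds**
F1 | step 5 | (S)-4-methylhexan-1-ol | CC[C@H](C)CCCO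
F2 | step 5 | (S)-1-bromo-4-methylhexane | CC[C@H](C)CCCBr
F3 | step 5 | (S)-(4-methylhexyl)magnesium bromide | CC[C@H](C)CCC[Mg]Br
F4 | step 2 | (S)-2-methylbutanal | CC[C@H](C)C=O
F5 | step 2 | ethyl (S,E)-4-methylhex-2-enoate | CC[C@H](C)/C=C/C(=O)OCC
F6 | step 2 | ethyl (S)-4-methylhexanoate | CC[C@H](C)CCC(=O)OCC
F7 | step 9 | (S)-14-methylhexadecyl methanesulfonate | CC[C@H](C)CCCCCCCCCCCCCOS(C)(=O)=O
F8 | step 9 | caesium 2,3-bis(benzyloxy)benzoate | [Cs+].[O-]C(=O)c1cccc(OCc2ccccc2)c1OCc1ccccc1
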